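## Retrosynthetic overview

1. The C6 chloride is installed last by SN2 inversion of a C6 allylic alcohol. The γ-lactone (C8–C17 bond, C8-OH, C17) comes from a SmI2 intramolecular Reformatsky reaction of a C7 2-bromopropionate onto a C8 ketone.
2. The ten-membered ring is not made by macrocyclisation (no RCM or NHK). An anionic allenyl oxy-Cope ring expansion of a trans-decalin cleaves C3–C8 and forms C5–C6, giving the 3Z-ene, the 5(16)-exo-methylene diene, C6–O and (after enolate hydroxylation) C7–O in one operation.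
3. The oxy-Cope substrate comes from a C8 propargyl enol ether: a Saucy–Marbet propargyl Claisen installs the C3 allene, then a (Z)-2-alkoxyvinyl group is added to the C8 ketone.
4. Decalin ring B is closed by an intramolecular Claisen condensation. Ring A comes from a catalytic enantioselective endo Diels–Alder of trans-piperylene with ethyl (E)-2-methyl-4-oxobut-2-enoate, which sets C1, C10 and C11.
5. Ring order: A (Diels–Alder) → B (Claisen cyclisation) → ten-membered ring (ring expansion of B) → γ-lactone.

**Conventions and assumptions**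

- Briarane numbering (C1–C20) is used for every intermediate. β means the face of the C15 methyl in the usual flat briarane drawing. The SMILES strings are definitive for configuration.
- Numbered compounds are carbon-skeleton reactants and isolated products; simple reagents are given by name and SMILES.
- Step 2 uses whichever antipode of the oxazaborolidinium catalyst gives the enantiomer of 4 shown.
- Nothing here has been run; all selectivities are predictions from the stated models.

## Route

**Step 1**
Reactants: 1, ethyl tiglate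
Product: 2, ethyl (E)-2-methyl-4-oxobut-2-enoate
Conditions: SeO2, 1,4-dioxane, 100 °C
Reagents that add atoms: selenium dioxide, O=[Se]=O
Why: Riley allylic oxidation; the Se(IV) ene step engages the α-carbon so the γ-methyl is oxidised to the aldehyde with the E geometry retained, as in the senecioate to 3-formylcrotonate oxidation.

**Step 2**
Reactants: 2, ethyl (E)-2-methyl-4-oxobut-2-enoate; 3, (E)-penta-1,3-diene
Product: 4, ethyl (1S,5S,6S)-6-formyl-1,5-dimethylcyclohex-3-ene-1-carboxylate (CHO, C15-Me and C20-Me all cis)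
Conditions: o-tolyl-CBS-oxazaborolidine·Tf2NH (20 mol%, enantiomer giving (1S,5S,6S)-4), CH2Cl2, −78 → −20 °C
Reagents that add atoms: none
Why: Enantioselective Lewis-acid-catalysed Diels–Alder; the catalyst-bound formyl group controls regiochemistry (methyl-bearing diene terminus bonds to the formyl-bearing carbon) and sits endo, placing C20-Me cis to CHO, while the E-dienophile places C15-Me cis to CHO, so C1, C10 and C11 are set together.

**Step 3**
Reactants: 4; 5, ethyl vinyl ether (as 1-ethoxyvinyllithium)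
Product: 6, ethyl (1S,5S,6S)-6-(1-hydroxy-2-oxopropyl)-1,5-dimethylcyclohex-3-ene-1-carboxylate (C9 carbinol epimers)
Conditions: 5, t-BuLi, THF, −78 → 0 °C; then 4, −78 °C; then 1 M HCl, THF, 0 °C
Reagents that add atoms: water, O (ketone oxygen after enol-ether hydrolysis)
Why: Acyl-anion-equivalent addition to the aldehyde (much faster than to the neopentyl ester) followed by enol-ether hydrolysis gives the C8 methyl ketone; the C9 configuration is irrelevant because C9 is re-set in step 8.

**Step 4**
Reactants: 6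
Product: 7, (4aS,5S,8aS)-4-hydroxy-5,8a-dimethyl-4a,5,8,8a-tetrahydronaphthalene-1,3(2H,4H)-dione (trans-fused; C2 and C8 carbonyls, C9-OH)
Conditions: LiHMDS (3.5 equiv), THF, −78 → 0 °C; aq. NH4Cl
Reagents that add atoms: none
Why: Intramolecular Claisen (Dieckmann-type) condensation of the kinetic methyl-ketone enolate (C3) onto the C2 ester closes ring B as a stabilised 1,3-dione enolate; the trans ring fusion is already fixed by the Diels–Alder.

**Step 5**
Reactants: 7; 8, propargyl alcohol
Product: 9, trans-decalin vinylogous ester (C2 ketone, C3=C8 enol ether carrying O-propargyl on C8, C9-OH, Δ12)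
Conditions: 8 (5 equiv), p-TsOH (cat.), benzene, reflux, Dean–Stark
Reagents that add atoms: none
Why: Acid-catalysed enol etherification of a cyclic 1,3-dione; the alcohol condenses at C8 and not at the C2 carbonyl, which is neopentyl (next to quaternary C1).

**Step 6**
Reactants: 9
Product: 10, trans-decalin 2-alkoxy-enedione (C2 and C9 ketones, C8 propargyl enol ether, Δ12)
Conditions: Dess–Martin periodinane, NaHCO3, CH2Cl2, 0 °C → rt
Reagents that add atoms: none
Why: Dess–Martin oxidation removes the C9 epimer mixture under neutral conditions, so C10 (now α to a ketone) is not epimerised.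

**Step 7**
Reactants: 10
Product: 11, 12α,13α-epoxide of 10
Conditions: mCPBA, NaHCO3, CH2Cl2, 0 °C
Reagents that add atoms: mCPBA, O=C(OO)c1cccc(Cl)c1
Why: Prilezhaev epoxidation of the only electron-rich alkene; attack is from the α-face because the β-face is blocked by the axial C15 and C20 methyls.

**Step 8**
Reactants: 11
Product: 12, 2β,9β-diol (C8 propargyl enol ether and 12α,13α-epoxide retained)
Conditions: DIBAL-H (4 equiv), THF, −78 °C; Rochelle salt; used crude
Reagents that add atoms: none
Why: 1,2-Reduction of the C9 ketone and the C2 vinylogous-ester carbonyl; hydride enters both from the α-face because β-approach is blocked by the axial C15 methyl (syn-axial at C9, vicinal at C2), giving the 2β,9β-diol.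

**Step 9**
Reactants: 12
Product: 13, 2β,9β-bis(TBS) ether of 12
Conditions: TBSOTf, 2,6-lutidine, CH2Cl2, −78 → 0 °C
Reagents that add atoms: TBSOTf, CC(C)(C)[Si](C)(C)OS(=O)(=O)C(F)(F)F
Why: Silylation under buffered conditions protects both carbinols and stabilises the acid-labile γ-alkoxy allylic alcohol.

**Step 10**
Reactants: 13
Product: 14, 12α-hydroxy-Δ13 allylic alcohol
Conditions: LiNEt2 (4 equiv), Et2O/hexane, 0 °C → rt
Reagents that add atoms: none
Why: Lithium-amide-mediated epoxide to allylic alcohol isomerisation (syn β-elimination); the pseudo-axial H14α on the CH2 is removed in preference to the tertiary H11, moving the alkene to C13=C14 and leaving the 12α C–O bond untouched.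

**Step 11**
Reactants: 14
Product: 15, 13α,14α-epoxy-12α-ol
Conditions: VO(acac)2 (5 mol%), t-BuOOH, CH2Cl2, 0 °C
Reagents that add atoms: tert-butyl hydroperoxide, CC(C)(C)OO
Why: Hydroxyl-directed vanadium epoxidation delivers oxygen syn to the 12α-OH (also the less hindered face) and leaves the undirected enol ether alone.

**Step 12**
Reactants: 15
Product: 16, 2β,9β,12α-tris(TBS) ether
Conditions: TBSOTf, 2,6-lutidine, CH2Cl2, −78 °C
Reagents that add atoms: TBSOTf, CC(C)(C)[Si](C)(C)OS(=O)(=O)C(F)(F)F
Why: Silylation of the remaining secondary alcohol so that all three future acetate positions carry the same group.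

**Step 13**
Reactants: 16
Product: 17, 3α-(propa-1,2-dienyl)-8-ketone (trans-decalin; 2β,9β,12α-tris-OTBS; 13α,14α-epoxide)
Conditions: o-xylene, 140 °C, base-washed glassware, BHT (cat.)
Reagents that add atoms: none
Why: Saucy–Marbet propargyl Claisen [3,3] rearrangement; the new C3–C4 bond forms on the α-face (anti to the C15 methyl and the 2β-OTBS), giving the equatorial 3α-allene, and neutral thermal conditions avoid isomerisation to a conjugated dienone.

**Step 14**
Reactants: 18, 4-methoxybenzyl alcohol; 19, vinyl acetate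
Product: 20, 4-methoxybenzyl vinyl ether
Conditions: [Ir(cod)Cl]2 (1 mol%), Na2CO3, toluene, 100 °C
Reagents that add atoms: none
Why: Iridium-catalysed transvinylation of an alcohol with vinyl acetate.

**Step 15**
Reactants: 20
Product: 21, (Z)-1-bromo-2-(4-methoxybenzyloxy)ethene
Conditions: Br2, CH2Cl2, −78 °C; then Et3N, → rt
Reagents that add atoms: bromine, BrBr
Why: Bromine addition then E2 dehydrobromination of the α,β-dibromo ether gives the Z-β-bromovinyl ether, as in the standard preparation of (Z)-1-bromo-2-ethoxyethene.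

**Step 16**
Reactants: 17; 21 (as the vinylcerium reagent)
Product: 22, 8β-hydroxy-8α-[(Z)-2-(PMB-oxy)vinyl]-3α-allenyl trans-decalin
Conditions: 21, t-BuLi (2 equiv), Et2O, −78 °C; CeCl3, THF, −78 °C; then 17
Reagents that add atoms: none
Why: Organocerium 1,2-addition (non-basic, so no enolisation or allene isomerisation); axial attack from the α-face, anti to the axial 9β-OTBS (Felkin–Anh), gives the equatorial 8β-OH and an axial alkenyl group cis to the 3α-allene.

**Step 17**
Reactants: 22
Product: 23, ten-membered α-ketol (3Z-ene, 5(16)-methylene, 6β-OPMB, 7β-OH, 8-ketone; 2β,9β,12α-tris-OTBS; 13α,14α-epoxide)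
Conditions: KHMDS, 18-crown-6, THF, −40 → 0 °C; then Davis oxaziridine, −78 °C; AcOH quench
Reagents that add atoms: 2-(phenylsulfonyl)-3-phenyloxaziridine, O=S(=O)(N1OC1c1ccccc1)c1ccccc1
Why: Proposed new method: the C8 alkoxide triggers a [3,3] shift through the only chair transition state open to the equatorial-allenyl/axial-alkenyl decalin (C2 pseudo-axial gives 3Z; the allene central carbon becomes C5 bearing the exo-methylene; the Z-enol ether terminus gives 6β-OPMB), and the ring-expanded enolate is hydroxylated on its exposed face to give 7β-OH; the closest known reactions are the anionic oxy-Cope ring expansion of 1,2-dialkenylcyclohexanols to cyclodecenones, the allenyl Cope rearrangement, and tandem oxy-Cope/enolate oxidation.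

**Step 18**
Reactants: 23; 24, 2-bromopropanoic acid (racemic)
Product: 25, 7α-(2-bromopropanoyloxy) ketone (mixture at CHBr, which is destroyed in step 19)
Conditions: PPh3, DIAD, THF, 0 °C → rt
Reagents that add atoms: none
Why: Mitsunobu esterification inverts C7 to the natural 7α-O configuration while attaching the C17–C19 unit.

**Step 19**
Reactants: 25
Product: 26, 8α-hydroxy γ-lactone (C8–C17 bond formed; natural C7, C8, C17; 6β-OPMB)
Conditions: SmI2 (2.2 equiv), THF, −78 °C
Reagents that add atoms: none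
Why: SmI2 intramolecular Reformatsky reaction; the samarium enolate can only reach the C8 carbonyl face syn to its O7 tether (C6–C7–C8–C9 antiperiplanar), giving 8α-OH, and the epimerisable C17 methyl settles trans to C9 (cis to 8-OH), with DBU equilibration available if a mixture forms.

**Step 20**
Reactants: 26
Product: 27, 2β,8α,9β,12α-tetraol (6β-OPMB)
Conditions: HF·pyridine, pyridine, THF, 0 °C → rt
Reagents that add atoms: none
Why: Buffered fluoride desilylation removes the three TBS groups; the PMB ether, hindered epoxide and lactone are expected to survive.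

**Step 21**
Reactants: 27
Product: 28, 2β,9β,12α-triacetate (8α-OH free, 6β-OPMB)
Conditions: Ac2O, pyridine, DMAP (cat.), CH2Cl2, 0 °C → rt
Reagents that add atoms: acetic anhydride, CC(=O)OC(C)=O
Why: Acetylation of the three secondary alcohols; the tertiary C8-OH does not react under these conditions.

**Step 22**
Reactants: 28
Product: 29, 6β-alcohol (6-epi-hydroxy analogue of the target)
Conditions: DDQ, CH2Cl2/pH 7 buffer, 0 °C
Reagents that add atoms: none
Why: Oxidative PMB cleavage under neutral conditions; the twisted, electron-poor diene is a poor partner for DDQ.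

**Step 23**
Reactants: 29
Product: 30, brianthein Z
Conditions: PPh3, hexachloroacetone, CH2Cl2, −20 → 0 °C
Reagents that add atoms: hexachloroacetone, ClC(Cl)(Cl)C(=O)C(Cl)(Cl)Cl
Why: Appel-type chlorination with Magid's reagent converts allylic alcohols to chlorides by SN2 with inversion and little allylic transposition, giving the 6α-chloride; the tertiary alcohol is inert.

## Compound list

1 | ethyl tiglate | C/C=C(\C)C(=O)OCC | starting material
2 | ethyl (E)-2-methyl-4-oxobut-2-enoate | O=C/C=C(\C)C(=O)OCC | intermediate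
3 | (E)-penta-1,3-diene | C/C=C/C=C | starting material
4 | ethyl (1S,5S,6S)-6-formyl-1,5-dimethylcyclohex-3-ene-1-carboxylate | CCOC(=O)[C@]1(C)[C@@H](C=O)[C@@H](C)C=CC1 | intermediate
5 | ethyl vinyl ether | C=COCC | starting material
6 | ethyl (1S,5S,6S)-6-(1-hydroxy-2-oxopropyl)-1,5-dimethylcyclohex-3-ene-1-carboxylate (C9 epimers) | CCOC(=O)[C@]1(C)[C@@H](C(O)C(C)=O)[C@@H](C)C=CC1 | intermediate
7 | (4aS,5S,8aS)-4-hydroxy-5,8a-dimethyl-4a,5,8,8a-tetrahydronaphthalene-1,3(2H,4H)-dione | O=C1CC(=O)C(O)[C@H]2[C@@H](C)C=CC[C@]12C | intermediate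
8 | propargyl alcohol | C#CCO | starting material
9 | trans-decalin vinylogous ester (C2=O, C8 O-propargyl enol ether, C9-OH) | O=C1C=C(OCC#C)C(O)[C@H]2[C@@H](C)C=CC[C@]12C | intermediate
10 | trans-decalin 2-alkoxy-enedione (C2=O, C9=O) | O=C1C=C(OCC#C)C(=O)[C@H]2[C@@H](C)C=CC[C@]12C | intermediate
11 | 12α,13α-epoxy enedione | O=C1C=C(OCC#C)C(=O)[C@H]2[C@@H](C)[C@@H]3O[C@@H]3C[C@]12C | intermediate
12 | 2β,9β-diol | O[C@H]1C=C(OCC#C)[C@@H](O)[C@H]2[C@@H](C)[C@@H]3O[C@@H]3C[C@]12C | intermediate
13 | 2β,9β-bis-TBS ether | CC(C)(C)[Si](C)(C)O[C@H]1C=C(OCC#C)[C@@H](O[Si](C)(C)C(C)(C)C)[C@H]2[C@@H](C)[C@@H]3O[C@@H]3C[C@]12C | intermediate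
14 | 12α-hydroxy-Δ13 allylic alcohol | CC(C)(C)[Si](C)(C)O[C@H]1C=C(OCC#C)[C@@H](O[Si](C)(C)C(C)(C)C)[C@H]2[C@@H](C)[C@H](O)C=C[C@]12C | intermediate
15 | 13α,14α-epoxy-12α-ol | CC(C)(C)[Si](C)(C)O[C@H]1C=C(OCC#C)[C@@H](O[Si](C)(C)C(C)(C)C)[C@H]2[C@@H](C)[C@H](O)[C@@H]3O[C@@H]3[C@]12C | intermediate
16 | 2β,9β,12α-tris-TBS propargyl enol ether | CC(C)(C)[Si](C)(C)O[C@H]1C=C(OCC#C)[C@@H](O[Si](C)(C)C(C)(C)C)[C@H]2[C@@H](C)[C@H](O[Si](C)(C)C(C)(C)C)[C@@H]3O[C@@H]3[C@]12C | intermediate
17 | 3α-allenyl-8-ketone | CC(C)(C)[Si](C)(C)O[C@H]1[C@H](C=C=C)C(=O)[C@@H](O[Si](C)(C)C(C)(C)C)[C@H]2[C@@H](C)[C@H](O[Si](C)(C)C(C)(C)C)[C@@H]3O[C@@H]3[C@]12C | intermediate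
18 | 4-methoxybenzyl alcohol | COc1ccc(CO)cc1 | starting material
19 | vinyl acetate | C=COC(C)=O | starting material
20 | 4-methoxybenzyl vinyl ether | C=COCc1ccc(OC)cc1 | intermediate
21 | (Z)-1-bromo-2-(4-methoxybenzyloxy)ethene | Br/C=C\OCc1ccc(OC)cc1 | intermediate
22 | 8β-hydroxy-8α-[(Z)-2-(PMB-oxy)vinyl]-3α-allenyl decalin | CC(C)(C)[Si](C)(C)O[C@H]1[C@H](C=C=C)[C@](O)(/C=C\OCc4ccc(OC)cc4)[C@@H](O[Si](C)(C)C(C)(C)C)[C@H]2[C@@H](C)[C@H](O[Si](C)(C)C(C)(C)C)[C@@H]3O[C@@H]3[C@]12C | intermediate
23 | ten-membered α-ketol (3Z, 5(16)-ene, 6β-OPMB, 7β-OH, 8-oxo) | C=C1/C=C\[C@H](O[Si](C)(C)C(C)(C)C)[C@]2(C)[C@H]([C@@H](C)[C@H](O[Si](C)(C)C(C)(C)C)[C@@H]3O[C@@H]32)[C@H](O[Si](C)(C)C(C)(C)C)C(=O)[C@H](O)[C@@H]1OCc1ccc(OC)cc1 | intermediate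
24 | 2-bromopropanoic acid | CC(Br)C(=O)O | starting material
25 | 7α-(2-bromopropanoyloxy) ketone | C=C1/C=C\[C@H](O[Si](C)(C)C(C)(C)C)[C@]2(C)[C@H]([C@@H](C)[C@H](O[Si](C)(C)C(C)(C)C)[C@@H]3O[C@@H]32)[C@H](O[Si](C)(C)C(C)(C)C)C(=O)[C@@H](OC(=O)C(C)Br)[C@@H]1OCc1ccc(OC)cc1 | intermediate
26 | 8α-hydroxy γ-lactone, tris-TBS, 6β-OPMB | C=C1/C=C\[C@H](O[Si](C)(C)C(C)(C)C)[C@]2(C)[C@H]([C@@H](C)[C@H](O[Si](C)(C)C(C)(C)C)[C@@H]3O[C@@H]32)[C@H](O[Si](C)(C)C(C)(C)C)[C@]2(O)[C@@H](C)C(=O)O[C@H]2[C@@H]1OCc1ccc(OC)cc1 | intermediate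
27 | 2,8,9,12-tetraol, 6β-OPMB | C=C1/C=C\[C@H](O)[C@]2(C)[C@H]([C@@H](C)[C@H](O)[C@@H]3O[C@@H]32)[C@H](O)[C@]2(O)[C@@H](C)C(=O)O[C@H]2[C@@H]1OCc1ccc(OC)cc1 | intermediate
28 | 2,9,12-triacetate, 6β-OPMB | C=C1/C=C\[C@H](OC(C)=O)[C@]2(C)[C@H]([C@@H](C)[C@H](OC(C)=O)[C@@H]3O[C@@H]32)[C@H](OC(C)=O)[C@]2(O)[C@@H](C)C(=O)O[C@H]2[C@@H]1OCc1ccc(OC)cc1 | intermediate
29 | 6β-alcohol (6-epi-hydroxy-deschloro brianthein Z) | C=C1/C=C\[C@H](OC(C)=O)[C@]2(C)[C@H]([C@@H](C)[C@H](OC(C)=O)[C@@H]3O[C@@H]32)[C@H](OC(C)=O)[C@]2(O)[C@@H](C)C(=O)O[C@H]2[C@@H]1O | intermediate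
30 | brianthein Z | C=C1/C=C\[C@H](OC(C)=O)[C@]2(C)[C@H]([C@@H](C)[C@H](OC(C)=O)[C@@H]3O[C@@H]32)[C@H](OC(C)=O)[C@]2(O)[C@@H](C)C(=O)O[C@H]2[C@H]1Cl | target

## Summary

**Total step count:** 23.
**Longest linear sequence:** 21 steps (steps 1–13 and 16–23, from ethyl tiglate); steps 14–15 are a two-step branch to reagent 21.

**Three steps most likely to fail, with fallbacks**

1. **Step 17 (allenyl anionic oxy-Cope with hydroxylation).** Risks: a boat transition state giving the 3E-olefin, β-elimination of the C6 alkoxide from the enolate, or C9→C8 silyl migration. Fallback: give up the ring expansion and use the conventional macrocyclisation. Keep ring A from 4, build a C2 aldehyde arm and a (Z)-vinyl iodide/diene arm from C9, and close C2–C3 by intramolecular Nozaki–Hiyama–Kishi coupling.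
2. **Step 18 (Mitsunobu on a hindered α-ketol; depends on the predicted 7β-OH).** Fallback: form the lactone C–O bond with inversion instead of the C–C bond. Protect the C7-OH, add a propionate enolate intermolecularly to the C8 ketone, deprotect and hydrolyse, then close the γ-lactone by Mitsunobu lactonisation at C7. If the hydroxylation instead gives 7α-OH directly, acylate with 2-bromopropionyl bromide and go to step 19.
3. **Step 23 (SN2 versus SN2′ in the final chlorination).** Fallback: reverse the allylic logic. Transpose 29 to the primary 16-hydroxy-Δ5(6) isomer (Re2O7-catalysed 1,3-hydroxyl shift) and return chlorine to C6 with SOCl2 by SNi′, which regenerates the 5(16)-exo-methylene.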